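## Retrosynthetic overview

- Feature (flavone locants, unit in brackets; unit 1 = the 5-hydroxy-7-methoxy-6-methylflavone, unit 2 = the apigenin half): ring B(1) is a 1,3,4-trisubstituted benzene. C1' carries C2(1), C4' carries OH para to it, and C3' carries C8(2) ortho to that OH. This is a 3-aryl-4-hydroxybenzoate.
- Key disconnection: ring B(1) is built from C3–C6 of methyl coumalate, whose ester carbon becomes C2(1), plus the two side-chain carbons of a (flavon-8-yl)acetic acid used as its bis(trimethylsilyl) ketene acetal. The sequence is [4+2], loss of CO2, loss of Me3SiOH.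
- The C3'(1)–C8(2) bond is therefore made earlier as an aryl–CH2 bond, by Negishi coupling of the 8-iodoflavone with a zinc ester enolate. Unit 2 comes from 2',4',6'-trihydroxyacetophenone and 4-benzyloxybenzaldehyde by the chalcone route.
- Ring C(1) is closed last, by cyclodehydration of the 1,3-diketone obtained from Claisen condensation of the new benzoate with 6-hydroxy-2,4-dimethoxy-3-methylacetophenone (made from 2,6-dimethoxytoluene). BCl3 then removes four benzyl groups and the 5-O-methyl group.
- Ring order: ring C(2) in step 4, ring B(1) in step 8, ring C(1) in step 13. Rings A(1), A(2) and B(2) are bought.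

Key step: step 8

Assumption: the SMILES has no descriptor for the C3'(1)–C8(2) axis, so the target is taken as axially unassigned and no atroposelection is attempted.

## Route

Step 1
Reactants: 1 2',4',6'-trihydroxyacetophenone
Product: 2 1-[2,4-bis(benzyloxy)-6-hydroxyphenyl]ethanone
Conditions: BnBr (2.1 equiv), K2CO3 (2.2 equiv), DMF, rt
Reagents that add atoms: benzyl bromide, BrCc1ccccc1
Why: Williamson etherification; with the halide limited to two equivalents, the para OH and one ortho OH are alkylated, while the last ortho OH stays free because it is hydrogen-bonded to the acetyl group.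

Step 2
Reactants: 2 1-[2,4-bis(benzyloxy)-6-hydroxyphenyl]ethanone
Product: 3 1-[4,6-bis(benzyloxy)-2-hydroxy-3-iodophenyl]ethanone
Conditions: N-iodosuccinimide (1.05 equiv), DMF, 0 °C → rt, dark
Reagents that add atoms: N-iodosuccinimide, O=C1CCC(=O)N1I
Why: Electrophilic aromatic iodination; C3 is ortho to the free phenol and flanked by OH and OBn, whereas C5 lies between two benzyloxy groups, so iodine should enter at C3, the carbon that becomes C8(2).

Step 3
Reactants: 3 1-[4,6-bis(benzyloxy)-2-hydroxy-3-iodophenyl]ethanone; 4 4-benzyloxybenzaldehyde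
Product: 5 (E)-1-[4,6-bis(benzyloxy)-2-hydroxy-3-iodophenyl]-3-[4-(benzyloxy)phenyl]prop-2-en-1-one
Conditions: KOH (10 equiv), EtOH/THF, rt; then 1 M HCl
Reagents that add atoms: none
Why: Claisen–Schmidt condensation; the methyl ketone enolate adds to the non-enolisable aldehyde, and E1cB loss of water gives the conjugated enone in its thermodynamically preferred E geometry.

Step 4
Reactants: 5 (E)-chalcone
Product: 6 5,7-bis(benzyloxy)-2-[4-(benzyloxy)phenyl]-8-iodochromen-4-one
Conditions: I2 (0.1 equiv), DMSO, 120 °C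
Reagents that add atoms: none
Why: Iodine-catalysed oxidative cyclisation of a 2'-hydroxychalcone (oxa-Michael closure and dehydrogenation, DMSO as terminal oxidant); only one phenol is free, so O1 forms next to the iodinated carbon and the halogen ends at C8(2).

Step 5
Reactants: 6 5,7-bis(benzyloxy)-2-[4-(benzyloxy)phenyl]-8-iodochromen-4-one
Product: 7 ethyl 2-{5,7-bis(benzyloxy)-2-[4-(benzyloxy)phenyl]-4-oxochromen-8-yl}acetate
Conditions: BrZnCH2CO2Et (2 equiv), Pd2(dba)3 (2.5 mol %), XPhos (10 mol %), THF, 60 °C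
Reagents that add atoms: (2-ethoxy-2-oxoethyl)zinc bromide, CCOC(=O)C[Zn]Br
Why: Negishi coupling of a Reformatsky reagent (palladium-catalysed α-arylation of a zinc ester enolate); oxidative addition of the C–I bond to zerovalent palladium, transmetalation and reductive elimination at a bulky biarylphosphine complex should tolerate the two ortho oxygens, and the weakly basic zinc enolate leaves the chromenone alone.

Step 6
Reactants: 7 ethyl (flavon-8-yl)acetate
Product: 8 2-{5,7-bis(benzyloxy)-2-[4-(benzyloxy)phenyl]-4-oxochromen-8-yl}acetic acid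
Conditions: LiOH·H2O (3 equiv), THF/EtOH/H2O, rt; then 1 M HCl to pH 3
Reagents that add atoms: lithium hydroxide, [Li+].[OH-]
Why: Ester saponification (BAc2) of an unhindered ethyl ester at room temperature, where benzyl ethers are inert and the flavone pyranone does not open.

Step 7
Reactants: 8 (flavon-8-yl)acetic acid
Product: 10 8-[2,2-bis(trimethylsilyloxy)vinyl]-5,7-bis(benzyloxy)-2-[4-(benzyloxy)phenyl]chromen-4-one, via trimethylsilyl ester 9 (not isolated)
Conditions: LiN(SiMe3)2 (1.05 equiv) then Me3SiCl (1.1 equiv), THF, −78 → 0 °C; LiN(SiMe3)2 (1.15 equiv) then Me3SiCl (1.4 equiv), −78 °C → rt; evaporation, toluene, filtration under Ar, used crude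
Reagents that add atoms: chlorotrimethylsilane, C[Si](C)(C)Cl
Why: Silyl ester formation followed by enolisation and O-silylation, the standard preparation of bis(silyl) ketene acetals; the benzylic α-protons of 9 are the most acidic C–H bonds present and lie within reach of the silylamide, which is too weak a base to metalate C3(2)–H.

Step 8
Reactants: 10 bis(trimethylsilyl) ketene acetal; 11 methyl coumalate (methyl 2-oxo-2H-pyran-5-carboxylate)
Product: 15 methyl 3-{5,7-bis(benzyloxy)-2-[4-(benzyloxy)phenyl]-4-oxochromen-8-yl}-4-hydroxybenzoate, via bridged lactone cycloadduct 12 (not isolated), via bis(silyloxy)cyclohexadiene ester 13 (not isolated), via aryl trimethylsilyl ether 14 (not isolated)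
Conditions: 11 (3 equiv), MeC(OSiMe3)=NSiMe3 (2 equiv), toluene, sealed tube, 110 °C; then 1 M HCl, THF, rt
Reagents that add atoms: none
Why: Inverse-electron-demand Diels–Alder reaction of a 2-pyrone: the electron-poor diene C3=C4–C5=C6 of 11 takes up the electron-rich C=C bond of 10 in a strongly asynchronous [4+2] addition (at the stepwise limit a Mukaiyama–Michael attack on C6 followed by closure of pyrone C3 onto the bis(silyloxy)carbenium carbon), which forms C2'(1)–C3'(1) and C4'(1)–C5'(1) and gives bridged lactone 12. Retro-[4+2] loss of CO2 turns 12 into cyclohexadiene 13, 1,2-elimination of Me3SiOH across C3'–C4' aromatises 13 to silyl ether 14, and dilute acid frees phenol 15. The closest known reactions are the cycloaddition–decarboxylation–elimination cascades of methyl coumalate with 1,1-dialkoxyalkenes and enol ethers, which give para-oxygenated benzoates; the present case differs in the silyl groups and in the bulk of the doubly ortho-substituted aryl group on the dienophile. Ring B(1) is closed as a six-membered carbocycle by intermolecular [4+2] cycloaddition, four carbons coming from the pyrone and two from the ketene acetal, and the three stereocentres of 12 and the one of 13 vanish on aromatisation, so that no stereocontrol is called for and the biaryl axis is set without bias. The selectivity needed is orientation, and it is secured by polarity matching: the nucleophilic aryl-bearing carbon of 10 pairs with C6 of 11 (β to the ester, δ to the lactone carbonyl) and the acetal carbon with C3, which puts the oxygen para to the ester and the aryl group ortho to the oxygen, while the donor-substituted C2(2)=C3(2) bond of the flavone is neither an active diene nor an active dienophile. MeC(OSiMe3)=NSiMe3 caps the released silanol as (Me3Si)2O, since free Me3SiOH would protonate a second molecule of 10.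

Step 9
Reactants: 15 methyl 3-(flavon-8-yl)-4-hydroxybenzoate
Product: 16 methyl 4-(benzyloxy)-3-{5,7-bis(benzyloxy)-2-[4-(benzyloxy)phenyl]-4-oxochromen-8-yl}benzoate
Conditions: BnBr (1.3 equiv), K2CO3 (2 equiv), DMF, 50 °C
Reagents that add atoms: benzyl bromide, BrCc1ccccc1
Why: Williamson etherification masks the phenol, whose phenoxide would otherwise consume base and deactivate the para ester toward the enolate in step 12.

Step 10
Reactants: 17 2,6-dimethoxytoluene
Product: 19 3,5-dimethoxy-4-methylphenol, via pinacol boronate 18 (not isolated)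
Conditions: [Ir(OMe)(cod)]2 (1.5 mol %), 4,4'-di-tert-butyl-2,2'-bipyridine (3 mol %), B2pin2 (0.55 equiv), THF, 80 °C; then 30 % H2O2, aq NaOH, 0 °C → rt; then 1 M HCl
Reagents that add atoms: bis(pinacolato)diboron, CC1(C)OB(OC1(C)C)B1OC(C)(C)C(C)(C)O1 (boryl group of 18); hydrogen peroxide, OO (phenol oxygen of 19)
Why: Sterically governed iridium-catalysed aromatic C–H borylation followed by oxidative C–B to C–O exchange; C4 is the only C–H of 17 without an ortho substituent, so boron and then oxygen enter para to the methyl group, a site that electrophilic substitution cannot reach.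

Step 11
Reactants: 19 3,5-dimethoxy-4-methylphenol
Product: 20 1-(6-hydroxy-2,4-dimethoxy-3-methylphenyl)ethanone
Conditions: AcOH (3 equiv), BF3·OEt2, 85 °C; then H2O
Reagents that add atoms: acetic acid, CC(=O)O
Why: Friedel–Crafts (Fries-type) ortho-acylation of an activated phenol; the para position is blocked by methyl and the two ortho positions are equivalent, so a single o-hydroxyacetophenone should form, and BF3 does not cleave the methyl ethers.

Step 12
Reactants: 16 methyl 4-(benzyloxy)-3-(flavon-8-yl)benzoate; 20 1-(6-hydroxy-2,4-dimethoxy-3-methylphenyl)ethanone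
Product: 21 1-{4-(benzyloxy)-3-[5,7-bis(benzyloxy)-2-(4-benzyloxyphenyl)-4-oxochromen-8-yl]phenyl}-3-(6-hydroxy-2,4-dimethoxy-3-methylphenyl)propane-1,3-dione
Conditions: 20 (1.5 equiv), LiN(SiMe3)2 (4 equiv), THF, −78 → −10 °C; then 16 (1 equiv), −78 °C → rt; then 1 M HCl
Reagents that add atoms: none
Why: Crossed Claisen condensation of the dilithiated o-hydroxyacetophenone (phenoxide and enolate) with a non-enolisable methyl benzoate, an established entry to flavone 1,3-diketones, driven forward by deprotonation of the 1,3-diketone as it forms.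

Step 13
Reactants: 21 1,3-diketone
Product: 22 8-[2-(benzyloxy)-5-(5,7-dimethoxy-6-methyl-4-oxochromen-2-yl)phenyl]-5,7-bis(benzyloxy)-2-[4-(benzyloxy)phenyl]chromen-4-one
Conditions: NaOAc, AcOH, 100 °C
Reagents that add atoms: none
Why: Acid cyclodehydration (hemiketal formation by the only free phenol, then loss of water) closes ring C(1) in a buffered medium that spares benzyl ethers; because the oxygen next to the methyl-bearing carbon is still a methyl ether, only the 6-methyl flavone can form, not the 8-methyl isomer.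

Step 14
Reactants: 22 tetra-O-benzyl 5-O-methyl biflavone
Product: 23 8-[2-hydroxy-5-(5-hydroxy-7-methoxy-6-methyl-4-oxochromen-2-yl)phenyl]-5,7-dihydroxy-2-(4-hydroxyphenyl)chromen-4-one (CNP0113589.0)
Conditions: BCl3 (15 equiv), C6HMe5 (12 equiv), CH2Cl2, −78 °C → rt; then H2O
Reagents that add atoms: none
Why: Lewis acid ether cleavage; BCl3 with pentamethylbenzene as benzyl cation trap removes the four benzyl ethers in the cold, and on warming the boron chelate between C4(1)=O and O5(1) directs demethylation to the 5-methoxy group alone, while the unchelated 7-methoxy group is inert to BCl3 and the mild aprotic conditions give no Wessely–Moser isomerisation.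

## Compound list

1 | 2',4',6'-trihydroxyacetophenone | CC(=O)c1c(O)cc(O)cc1O | starting material
2 | 1-[2,4-bis(benzyloxy)-6-hydroxyphenyl]ethanone | CC(=O)c1c(O)cc(OCc2ccccc2)cc1OCc1ccccc1 | intermediate
3 | 1-[4,6-bis(benzyloxy)-2-hydroxy-3-iodophenyl]ethanone | CC(=O)c1c(O)c(I)c(OCc2ccccc2)cc1OCc1ccccc1 | intermediate
4 | 4-benzyloxybenzaldehyde | O=Cc1ccc(OCc2ccccc2)cc1 | starting material
5 | (E)-1-[4,6-bis(benzyloxy)-2-hydroxy-3-iodophenyl]-3-[4-(benzyloxy)phenyl]prop-2-en-1-one | O=C(/C=C/c1ccc(OCc2ccccc2)cc1)c1c(O)c(I)c(OCc2ccccc2)cc1OCc1ccccc1 | intermediate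
6 | 5,7-bis(benzyloxy)-2-[4-(benzyloxy)phenyl]-8-iodochromen-4-one | O=c1cc(-c2ccc(OCc3ccccc3)cc2)oc2c(I)c(OCc3ccccc3)cc(OCc3ccccc3)c12 | intermediate
7 | ethyl 2-{5,7-bis(benzyloxy)-2-[4-(benzyloxy)phenyl]-4-oxochromen-8-yl}acetate | CCOC(=O)Cc1c(OCc2ccccc2)cc(OCc2ccccc2)c2c(=O)cc(-c3ccc(OCc4ccccc4)cc3)oc12 | intermediate
8 | 2-{5,7-bis(benzyloxy)-2-[4-(benzyloxy)phenyl]-4-oxochromen-8-yl}acetic acid | OC(=O)Cc1c(OCc2ccccc2)cc(OCc2ccccc2)c2c(=O)cc(-c3ccc(OCc4ccccc4)cc3)oc12 | intermediate
9 | trimethylsilyl 2-{5,7-bis(benzyloxy)-2-[4-(benzyloxy)phenyl]-4-oxochromen-8-yl}acetate | C[Si](C)(C)OC(=O)Cc1c(OCc2ccccc2)cc(OCc2ccccc2)c2c(=O)cc(-c3ccc(OCc4ccccc4)cc3)oc12 | intermediate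
10 | 8-[2,2-bis(trimethylsilyloxy)vinyl]-5,7-bis(benzyloxy)-2-[4-(benzyloxy)phenyl]chromen-4-one | C[Si](C)(C)OC(O[Si](C)(C)C)=Cc1c(OCc2ccccc2)cc(OCc2ccccc2)c2c(=O)cc(-c3ccc(OCc4ccccc4)cc3)oc12 | intermediate
11 | methyl coumalate (methyl 2-oxo-2H-pyran-5-carboxylate) | COC(=O)C1=COC(=O)C=C1 | starting material
12 | methyl 7-{5,7-bis(benzyloxy)-2-[4-(benzyloxy)phenyl]-4-oxochromen-8-yl}-3-oxo-8,8-bis(trimethylsilyloxy)-2-oxabicyclo[2.2.2]oct-5-ene-6-carboxylate (racemic, relative configuration at C7 open and without consequence) | COC(=O)C1=CC2C(=O)OC1C(c1c(OCc3ccccc3)cc(OCc3ccccc3)c3c(=O)cc(-c4ccc(OCc5ccccc5)cc4)oc13)C2(O[Si](C)(C)C)O[Si](C)(C)C | intermediate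
13 | methyl 3-{5,7-bis(benzyloxy)-2-[4-(benzyloxy)phenyl]-4-oxochromen-8-yl}-4,4-bis(trimethylsilyloxy)cyclohexa-1,5-diene-1-carboxylate (racemic) | COC(=O)C1=CC(c2c(OCc3ccccc3)cc(OCc3ccccc3)c3c(=O)cc(-c4ccc(OCc5ccccc5)cc4)oc23)C(O[Si](C)(C)C)(O[Si](C)(C)C)C=C1 | intermediate
14 | methyl 3-{5,7-bis(benzyloxy)-2-[4-(benzyloxy)phenyl]-4-oxochromen-8-yl}-4-(trimethylsilyloxy)benzoate | COC(=O)c1ccc(O[Si](C)(C)C)c(-c2c(OCc3ccccc3)cc(OCc3ccccc3)c3c(=O)cc(-c4ccc(OCc5ccccc5)cc4)oc23)c1 | intermediate
15 | methyl 3-{5,7-bis(benzyloxy)-2-[4-(benzyloxy)phenyl]-4-oxochromen-8-yl}-4-hydroxybenzoate | COC(=O)c1ccc(O)c(-c2c(OCc3ccccc3)cc(OCc3ccccc3)c3c(=O)cc(-c4ccc(OCc5ccccc5)cc4)oc23)c1 | intermediate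
16 | methyl 4-(benzyloxy)-3-{5,7-bis(benzyloxy)-2-[4-(benzyloxy)phenyl]-4-oxochromen-8-yl}benzoate | COC(=O)c1ccc(OCc2ccccc2)c(-c2c(OCc3ccccc3)cc(OCc3ccccc3)c3c(=O)cc(-c4ccc(OCc5ccccc5)cc4)oc23)c1 | intermediate
17 | 2,6-dimethoxytoluene | COc1cccc(OC)c1C | starting material
18 | 2-(3,5-dimethoxy-4-methylphenyl)-4,4,5,5-tetramethyl-1,3,2-dioxaborolane | COc1cc(B2OC(C)(C)C(C)(C)O2)cc(OC)c1C | intermediate
19 | 3,5-dimethoxy-4-methylphenol | COc1cc(O)cc(OC)c1C | intermediate
20 | 1-(6-hydroxy-2,4-dimethoxy-3-methylphenyl)ethanone | CC(=O)c1c(O)cc(OC)c(C)c1OC | intermediate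
21 | 1-{4-(benzyloxy)-3-[5,7-bis(benzyloxy)-2-(4-benzyloxyphenyl)-4-oxochromen-8-yl]phenyl}-3-(6-hydroxy-2,4-dimethoxy-3-methylphenyl)propane-1,3-dione (drawn as the diketo tautomer) | COc1cc(O)c(C(=O)CC(=O)c2ccc(OCc3ccccc3)c(-c3c(OCc4ccccc4)cc(OCc4ccccc4)c4c(=O)cc(-c5ccc(OCc6ccccc6)cc5)oc34)c2)c(OC)c1C | intermediate
22 | 8-[2-(benzyloxy)-5-(5,7-dimethoxy-6-methyl-4-oxochromen-2-yl)phenyl]-5,7-bis(benzyloxy)-2-[4-(benzyloxy)phenyl]chromen-4-one | COc1cc2oc(-c3ccc(OCc4ccccc4)c(-c4c(OCc5ccccc5)cc(OCc5ccccc5)c5c(=O)cc(-c6ccc(OCc7ccccc7)cc6)oc45)c3)cc(=O)c2c(OC)c1C | intermediate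
23 | 8-[2-hydroxy-5-(5-hydroxy-7-methoxy-6-methyl-4-oxochromen-2-yl)phenyl]-5,7-dihydroxy-2-(4-hydroxyphenyl)chromen-4-one (CNP0113589.0) | COc1cc2oc(-c3ccc(O)c(-c4c(O)cc(O)c5c(=O)cc(-c6ccc(O)cc6)oc45)c3)cc(=O)c2c(O)c1C | target

## Step count and risks

Total step count: 14.
Longest linear sequence: 12 (steps 1–9 and 12–14). Steps 10–11 form the two-step side branch to 20.

**Step 8.**
- What may go wrong: bond formation at the hindered aryl-bearing carbon of the ketene acetal may be too slow. Three processes could then take over: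
  - thermal self-dimerisation of the pyrone;
  - protonation or O-to-C silyl shift of the ketene acetal;
  - Michael addition at C6 followed by opening of the pyrone instead of ring closure.
- Fallback: Suzuki–Miyaura biaryl coupling, which builds the C3'(1)–C8(2) bond directly instead of building ring B. It sets out from iodoflavone 6 and comes back at benzyl ether 16.
  - Commercial methyl 4-hydroxy-3-iodobenzoate is benzylated (BnBr, K2CO3, DMF) to methyl 4-(benzyloxy)-3-iodobenzoate F1.
  - Miyaura borylation (B2pin2, PdCl2(dppf), KOAc, dioxane, 90 °C) gives methyl 4-(benzyloxy)-3-(4,4,5,5-tetramethyl-1,3,2-dioxaborolan-2-yl)benzoate F2.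
  - Coupling of F2 with 6 (Pd(OAc)2, SPhos, K3PO4, dioxane/H2O, 90 °C) should give 16. Steps 5–9 then fall away.

**Step 12.**
- What may go wrong: intermolecular attack of the hindered lithium enolate on the methyl ester may lag behind proton exchange, or behind reversible conjugate attack at C2(2) of the flavone already present. The condensation would then stall or the ester would be consumed unproductively.
- Fallback: Baker–Venkataraman rearrangement, an intramolecular acyl transfer in place of the intermolecular Claisen step. It sets out from 16 and comes back at 21.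
  - 16 is saponified (LiOH, THF/H2O) to 4-(benzyloxy)-3-{5,7-bis(benzyloxy)-2-[4-(benzyloxy)phenyl]-4-oxochromen-8-yl}benzoic acid F3.
  - F3 is esterified with phenol 20 (EDC·HCl, DMAP, CH2Cl2) to 2-acetyl-3,5-dimethoxy-4-methylphenyl 4-(benzyloxy)-3-{5,7-bis(benzyloxy)-2-[4-(benzyloxy)phenyl]-4-oxochromen-8-yl}benzoate F4.
  - LiN(SiMe3)2 in THF (−78 → 0 °C) moves the aroyl group from oxygen to the enolate carbon to give 21.

**Step 14.**
- What may go wrong: partly deprotected boron phenoxides may precipitate and stop the cleavage short. Benzyl cations may escape the trap and alkylate the phloroglucinol ring. Prolonged warming may start demethylation at O7(1).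
- Fallback: the two tasks are separated and the benzyl groups are removed reductively. It sets out from 22 and comes back at 23.
  - Hydrogenolysis (H2, 10 % Pd/C, THF/MeOH, rt) gives 8-[5-(5,7-dimethoxy-6-methyl-4-oxochromen-2-yl)-2-hydroxyphenyl]-5,7-dihydroxy-2-(4-hydroxyphenyl)chromen-4-one F5.
  - Chelation-controlled demethylation of the peri methoxy group (AlCl3, MeCN, 70 °C; then dilute HCl) gives 23.

Further compounds
F1 | step 8 | methyl 4-(benzyloxy)-3-iodobenzoate | COC(=O)c1ccc(OCc2ccccc2)c(I)c1
F2 | step 8 | methyl 4-(benzyloxy)-3-(4,4,5,5-tetramethyl-1,3,2-dioxaborolan-2-yl)benzoate | COC(=O)c1ccc(OCc2ccccc2)c(B2OC(C)(C)C(C)(C)O2)c1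
F3 | step 12 | 4-(benzyloxy)-3-{5,7-bis(benzyloxy)-2-[4-(benzyloxy)phenyl]-4-oxochromen-8-yl}benzoic acid | OC(=O)c1ccc(OCc2ccccc2)c(-c2c(OCc3ccccc3)cc(OCc3ccccc3)c3c(=O)cc(-c4ccc(OCc5ccccc5)cc4)oc23)c1
F4 | step 12 | 2-acetyl-3,5-dimethoxy-4-methylphenyl 4-(benzyloxy)-3-{5,7-bis(benzyloxy)-2-[4-(benzyloxy)phenyl]-4-oxochromen-8-yl}benzoate | CC(=O)c1c(OC(=O)c2ccc(OCc3ccccc3)c(-c3c(OCc4ccccc4)cc(OCc4ccccc4)c4c(=O)cc(-c5ccc(OCc6ccccc6)cc5)oc34)c2)cc(OC)c(C)c1OC
F5 | step 14 | 8-[5-(5,7-dimethoxy-6-methyl-4-oxochromen-2-yl)-2-hydroxyphenyl]-5,7-dihydroxy-2-(4-hydroxyphenyl)chromen-4-one | COc1cc2oc(-c3ccc(O)c(-c4c(O)cc(O)c5c(=O)cc(-c6ccc(O)cc6)oc45)c3)cc(=O)c2c(OC)c1C
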